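The whole plan rests on sending the C6 prenyl of ring A and the C5' prenyl of ring B back to the neighbouring oxygens: each lies ortho to a free phenol (5-OH, 4'-OH), so both C–C bonds can arise from [3,3] shifts of 1,1-dimethylallyl ethers on O5 and O4'. One heating of the bis-ether should make the C6–CH2 and C5'–CH2 bonds, unmask both phenols and leave C8 alone, because C8 is not ortho to O5. The precursor is the (2R)-flavanone with tertiary allyl ethers on O5 and O4', a prenyl group on C3' and a triisopropylsilyl ether on O7, assembled by enantioselective rhodium-catalysed arylation of a chromone at C2.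

Key step: step 9

Remark: O7 is carried as a triisopropylsilyl ether, because an aryl silyl ether para to the C4 carbonyl has to outlast DBU and the aqueous rhodium step. Commercial 3-chloro-3-methylbut-1-yne serves as the propargyl donor, and both tertiary ethers are in place before the halves are joined, so that no base meets the flavanone.

Step 1
Reactants: 1 5,7-dihydroxy-4H-chromen-4-one (5,7-dihydroxychromone)
Product: 2 5-hydroxy-7-(triisopropylsilyloxy)-4H-chromen-4-one
Conditions: TIPSCl (1.05 equiv), imidazole, DMF, 0 °C to rt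
Reagents that add atoms: chlorotri(propan-2-yl)silane (TIPSCl), CC(C)[Si](Cl)(C(C)C)C(C)C
Why: Phenol silylation, expected at O7 alone because the 7-OH is the acidic, unhindered hydroxyl while the 5-OH is locked in a hydrogen bond to the C4 carbonyl.

Step 2
Reactants: 2 5-hydroxy-7-(triisopropylsilyloxy)-4H-chromen-4-one; 3 3-chloro-3-methylbut-1-yne
Product: 4 5-[(2-methylbut-3-yn-2-yl)oxy]-7-(triisopropylsilyloxy)-4H-chromen-4-one
Conditions: 3 (1.5 equiv), CuCl2·2H2O (1 mol%), DBU (1.3 equiv), MeCN, 0 °C to rt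
Reagents that add atoms: none
Why: Copper-catalysed propargylic etherification of a phenol, in which DBU opens the 5-OH chelate by deprotonation and the phenoxide adds to the copper acetylide/allenylidene formed from the tertiary chloride, so the hindered tertiary ether forms without an SN2 displacement.

Step 3
Reactants: 4 5-[(2-methylbut-3-yn-2-yl)oxy]-7-(triisopropylsilyloxy)-4H-chromen-4-one
Product: 5 5-[(2-methylbut-3-en-2-yl)oxy]-7-(triisopropylsilyloxy)-4H-chromen-4-one
Conditions: H2 (1 atm), Pd/CaCO3 poisoned with Pb(OAc)2, quinoline, EtOAc, rt, stopped after 1 equiv H2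
Reagents that add atoms: none
Why: Lindlar semihydrogenation, where the poisoned palladium surface should reduce the terminal alkyne to the vinyl group and spare the chromone C2=C3 bond, the silyl ether and the tertiary C–O bond.

Step 4
Reactants: 6 4-bromophenol; 7 1-bromo-3-methylbut-2-ene (prenyl bromide)
Product: 8 4-bromo-2-(3-methylbut-2-en-1-yl)phenol
Conditions: NaH (1.0 equiv), toluene, 0 °C; then 7 (0.9 equiv), 0 °C to rt
Reagents that add atoms: none
Why: Ortho C-alkylation of a sodium phenoxide, which as a tight aggregate in toluene reacts at carbon, and since para is blocked by bromine the prenyl group should enter at C2, the slight excess of phenoxide limiting a second alkylation.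

Step 5
Reactants: 8 4-bromo-2-(3-methylbut-2-en-1-yl)phenol; 3 3-chloro-3-methylbut-1-yne
Product: 9 4-bromo-2-(3-methylbut-2-en-1-yl)-1-[(2-methylbut-3-yn-2-yl)oxy]benzene
Conditions: 3 (1.3 equiv), CuCl2·2H2O (1 mol%), DBU (1.3 equiv), MeCN, 0 °C
Reagents that add atoms: none
Why: The same copper-catalysed propargylic etherification, here on an unchelated phenol, which is the standard substrate for this reaction.

Step 6
Reactants: 9 4-bromo-2-(3-methylbut-2-en-1-yl)-1-[(2-methylbut-3-yn-2-yl)oxy]benzene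
Product: 10 4-bromo-2-(3-methylbut-2-en-1-yl)-1-[(2-methylbut-3-en-2-yl)oxy]benzene
Conditions: H2 (1 atm), Pd/CaCO3 poisoned with Pb(OAc)2, quinoline, EtOAc, rt, stopped after 1 equiv H2
Reagents that add atoms: none
Why: Lindlar semihydrogenation of the terminal alkyne, under which the trisubstituted prenyl alkene and the aryl bromide should not react.

Step 7
Reactants: 10 4-bromo-2-(3-methylbut-2-en-1-yl)-1-[(2-methylbut-3-en-2-yl)oxy]benzene
Product: 13 {3-(3-methylbut-2-en-1-yl)-4-[(2-methylbut-3-en-2-yl)oxy]phenyl}boronic acid, via aryllithium 11 (not isolated), via lithium aryltriisopropoxyborate 12 (not isolated)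
Conditions: n-BuLi (1.05 equiv), THF, −78 °C; B(OiPr)3 (1.5 equiv), −78 to 0 °C; aq NH4Cl
Reagents that add atoms: triisopropyl borate, CC(C)OB(OC(C)C)OC(C)C; water, O
Why: Bromine–lithium exchange and borylation of the aryllithium followed by hydrolysis, which the ether should survive because its oxygen-bearing carbon is quaternary (no Wittig rearrangement) and the work-up is close to neutral.

Step 8
Reactants: 5 5-[(2-methylbut-3-en-2-yl)oxy]-7-(triisopropylsilyloxy)-4H-chromen-4-one; 13 {3-(3-methylbut-2-en-1-yl)-4-[(2-methylbut-3-en-2-yl)oxy]phenyl}boronic acid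
Product: 14 (2R)-5-[(2-methylbut-3-en-2-yl)oxy]-2-{3-(3-methylbut-2-en-1-yl)-4-[(2-methylbut-3-en-2-yl)oxy]phenyl}-7-(triisopropylsilyloxy)-2,3-dihydro-4H-chromen-4-one
Conditions: 13 (1.5 equiv), [Rh(OH)((R)-MeO-F12-BIPHEP)]2 (1.5 mol%), CH2Cl2/H2O 10:1, 25 °C, no added base
Reagents that add atoms: none
Why: Hayashi–Miyaura asymmetric 1,4-addition, in which the aryl group passes from boron to monovalent rhodium, inserts across the chromone C2=C3 bond and the rhodium enolate is protonated by water; the C2 stereocentre is set by the catalyst, whose R-configured ligand (R)-2,2'-bis[bis(3,4,5-trifluorophenyl)phosphino]-6,6'-dimethoxy-1,1'-biphenyl should, by the quadrant model that holds for 2-cyclohexenone, expose the chromone face that leads to 2R, while the base-free medium keeps the flavanone closed and the aryl–rhodium species is not expected to insert into the unactivated vinyl groups.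

Step 9
Reactants: 14 (2R)-5-[(2-methylbut-3-en-2-yl)oxy]-2-{3-(3-methylbut-2-en-1-yl)-4-[(2-methylbut-3-en-2-yl)oxy]phenyl}-7-(triisopropylsilyloxy)-2,3-dihydro-4H-chromen-4-one
Product: 18 (2R)-5-hydroxy-2-[4-hydroxy-3,5-bis(3-methylbut-2-en-1-yl)phenyl]-6-(3-methylbut-2-en-1-yl)-7-(triisopropylsilyloxy)-2,3-dihydro-4H-chromen-4-one, via ring A dienone 15 (not isolated), via ring A phenol 16 (not isolated), via ring B dienone 17 (not isolated)
Conditions: toluene (degassed, 0.02 M), 110 °C, sealed tube under Ar, base-washed glassware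
Reagents that add atoms: none
Why: Each aryl 1,1-dimethylallyl ether should pass through a concerted chair-like [3,3] shift in which the CH2 end of its vinyl group bonds to the ring carbon ortho to the departing oxygen, so the tertiary ether emerges as a linear 3-methylbut-2-enyl group and the cyclohexa-2,4-dienones 15 and 17 tautomerise to the phenols 16 and 18; ring A is expected to react first, but either order converges on 18. This is the aromatic Claisen rearrangement of reverse-prenyl aryl ethers, a standard entry to ortho-prenylphenols, run here twice in one flask. No ring is closed and no stereocentre is created; C2 is a spectator that the neutral aprotic medium should leave untouched, since opening of the pyranone ring to a chalcone needs base or acid. On ring A the group leaving O5 can reach only C6 or the quaternary ring-fusion carbon C4a, from which it can only return, whereas C8 lies para to O5 and would require a further Cope shift that builds a quaternary centre, a path that enolisation of the C6 dienone to the carbonyl-chelated 5-OH should outrun. On ring B the C3' position already holds a prenyl group, so bonding there gives a dienone that cannot aromatise and reverts, which funnels the material to C5'. The silyl ether on O7 and the absence of acid keep the tertiary ethers from ionising and the new ortho-prenylphenols from closing to chromans.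

Step 10
Reactants: 18 (2R)-5-hydroxy-2-[4-hydroxy-3,5-bis(3-methylbut-2-en-1-yl)phenyl]-6-(3-methylbut-2-en-1-yl)-7-(triisopropylsilyloxy)-2,3-dihydro-4H-chromen-4-one
Product: 19 (2R)-5,7-dihydroxy-2-[4-hydroxy-3,5-bis(3-methylbut-2-en-1-yl)phenyl]-6-(3-methylbut-2-en-1-yl)-2,3-dihydro-4H-chromen-4-one
Conditions: TBAF (1.2 equiv), AcOH (1.5 equiv), THF, 0 °C
Reagents that add atoms: none
Why: Fluoride desilylation of the silyl ether of an acidic phenol, buffered with acetic acid so that the medium stays below the basicity at which a 4'-hydroxyflavanone opens and loses its C2 configuration and well short of the acidity that would cyclise a prenyl group onto a phenol.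

Compound list
1 | 5,7-dihydroxy-4H-chromen-4-one | O=c1ccoc2cc(O)cc(O)c12 | starting material
2 | 5-hydroxy-7-(triisopropylsilyloxy)-4H-chromen-4-one | O=c1ccoc2cc(O[Si](C(C)C)(C(C)C)C(C)C)cc(O)c12 | intermediate
3 | 3-chloro-3-methylbut-1-yne | CC(C)(Cl)C#C | starting material
4 | 5-[(2-methylbut-3-yn-2-yl)oxy]-7-(triisopropylsilyloxy)-4H-chromen-4-one | O=c1ccoc2cc(O[Si](C(C)C)(C(C)C)C(C)C)cc(OC(C)(C)C#C)c12 | intermediate
5 | 5-[(2-methylbut-3-en-2-yl)oxy]-7-(triisopropylsilyloxy)-4H-chromen-4-one | O=c1ccoc2cc(O[Si](C(C)C)(C(C)C)C(C)C)cc(OC(C)(C)C=C)c12 | intermediate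
6 | 4-bromophenol | Oc1ccc(Br)cc1 | starting material
7 | 1-bromo-3-methylbut-2-ene (prenyl bromide) | CC(C)=CCBr | starting material
8 | 4-bromo-2-(3-methylbut-2-en-1-yl)phenol | CC(C)=CCc1cc(Br)ccc1O | intermediate
9 | 4-bromo-2-(3-methylbut-2-en-1-yl)-1-[(2-methylbut-3-yn-2-yl)oxy]benzene | CC(C)=CCc1cc(Br)ccc1OC(C)(C)C#C | intermediate
10 | 4-bromo-2-(3-methylbut-2-en-1-yl)-1-[(2-methylbut-3-en-2-yl)oxy]benzene | CC(C)=CCc1cc(Br)ccc1OC(C)(C)C=C | intermediate
11 | {3-(3-methylbut-2-en-1-yl)-4-[(2-methylbut-3-en-2-yl)oxy]phenyl}lithium (not isolated) | [Li]c1ccc(OC(C)(C)C=C)c(CC=C(C)C)c1 | intermediate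
12 | lithium {3-(3-methylbut-2-en-1-yl)-4-[(2-methylbut-3-en-2-yl)oxy]phenyl}tri(propan-2-yloxy)borate (not isolated) | CC(C)=CCc1cc([B-](OC(C)C)(OC(C)C)OC(C)C)ccc1OC(C)(C)C=C.[Li+] | intermediate
13 | {3-(3-methylbut-2-en-1-yl)-4-[(2-methylbut-3-en-2-yl)oxy]phenyl}boronic acid | CC(C)=CCc1cc(B(O)O)ccc1OC(C)(C)C=C | intermediate
14 | (2R)-5-[(2-methylbut-3-en-2-yl)oxy]-2-{3-(3-methylbut-2-en-1-yl)-4-[(2-methylbut-3-en-2-yl)oxy]phenyl}-7-(triisopropylsilyloxy)-2,3-dihydro-4H-chromen-4-one | CC(C)=CCc1cc([C@H]2CC(=O)c3c(cc(O[Si](C(C)C)(C(C)C)C(C)C)cc3OC(C)(C)C=C)O2)ccc1OC(C)(C)C=C | intermediate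
15 | ring A dienone: (2R)-6-(3-methylbut-2-en-1-yl)-2-{3-(3-methylbut-2-en-1-yl)-4-[(2-methylbut-3-en-2-yl)oxy]phenyl}-7-(triisopropylsilyloxy)-2,3-dihydro-4H-chromene-4,5(6H)-dione, C6 unassigned (not isolated) | CC(C)=CCc1cc([C@H]2CC(=O)C3=C(C=C(O[Si](C(C)C)(C(C)C)C(C)C)C(CC=C(C)C)C3=O)O2)ccc1OC(C)(C)C=C | intermediate
16 | ring A phenol: (2R)-5-hydroxy-6-(3-methylbut-2-en-1-yl)-2-{3-(3-methylbut-2-en-1-yl)-4-[(2-methylbut-3-en-2-yl)oxy]phenyl}-7-(triisopropylsilyloxy)-2,3-dihydro-4H-chromen-4-one (not isolated) | CC(C)=CCc1cc([C@H]2CC(=O)c3c(cc(O[Si](C(C)C)(C(C)C)C(C)C)c(CC=C(C)C)c3O)O2)ccc1OC(C)(C)C=C | intermediate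
17 | ring B dienone: (2R)-5-hydroxy-6-(3-methylbut-2-en-1-yl)-2-[3,5-bis(3-methylbut-2-en-1-yl)-4-oxocyclohexa-1,5-dien-1-yl]-7-(triisopropylsilyloxy)-2,3-dihydro-4H-chromen-4-one, ring sp3 carbon unassigned (not isolated) | CC(C)=CCC1=CC([C@H]2CC(=O)c3c(cc(O[Si](C(C)C)(C(C)C)C(C)C)c(CC=C(C)C)c3O)O2)=CC(CC=C(C)C)C1=O | intermediate
18 | (2R)-5-hydroxy-2-[4-hydroxy-3,5-bis(3-methylbut-2-en-1-yl)phenyl]-6-(3-methylbut-2-en-1-yl)-7-(triisopropylsilyloxy)-2,3-dihydro-4H-chromen-4-one | CC(C)=CCc1cc([C@H]2CC(=O)c3c(cc(O[Si](C(C)C)(C(C)C)C(C)C)c(CC=C(C)C)c3O)O2)cc(CC=C(C)C)c1O | intermediate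
19 | (2R)-5,7-dihydroxy-2-[4-hydroxy-3,5-bis(3-methylbut-2-en-1-yl)phenyl]-6-(3-methylbut-2-en-1-yl)-2,3-dihydro-4H-chromen-4-one | CC(C)=CCc1cc([C@H]2CC(=O)c3c(cc(O)c(CC=C(C)C)c3O)O2)cc(CC=C(C)C)c1O | target

Total step count: 10. Longest linear sequence: 7 steps (steps 4, 5, 6, 7, 8, 9, 10); the ring A branch (steps 1 to 3) joins at step 8.

Steps most likely to fail

Step 9. The tertiary C–O bonds may break heterolytically and lose the allyl unit instead of transferring it. The slower, unchelated ring B shift may also need heating long enough for the new prenylphenols to cyclise or for C2 to erode by reversible ring opening. The fallback moves the ring B shift to a stage without a stereocentre; it sets out from 10 and 5 and rejoins the route at 19. Bromide 10 is heated in toluene at 120 °C to give, by the same Claisen shift, 4-bromo-2,6-bis(3-methylbut-2-en-1-yl)phenol F1. TBSCl and imidazole in DMF convert it into tert-butyl[4-bromo-2,6-bis(3-methylbut-2-en-1-yl)phenoxy]dimethylsilane F2. n-BuLi in THF at −78 °C gives [4-(tert-butyldimethylsilyloxy)-3,5-bis(3-methylbut-2-en-1-yl)phenyl]lithium F3, B(OiPr)3 turns it into the lithium aryltri(propan-2-yloxy)borate F4, and aqueous NH4Cl releases [4-(tert-butyldimethylsilyloxy)-3,5-bis(3-methylbut-2-en-1-yl)phenyl]boronic acid F5. Addition of F5 to chromone 5 under the conditions of step 8 gives (2R)-2-[4-(tert-butyldimethylsilyloxy)-3,5-bis(3-methylbut-2-en-1-yl)phenyl]-5-[(2-methylbut-3-en-2-yl)oxy]-7-(triisopropylsilyloxy)-2,3-dihydro-4H-chromen-4-one F6, which holds a single tertiary ether, on O5. Its one chelation-assisted shift is run with Eu(fod)3 (10 mol%) in CHCl3 at 50 °C and gives (2R)-2-[4-(tert-butyldimethylsilyloxy)-3,5-bis(3-methylbut-2-en-1-yl)phenyl]-5-hydroxy-6-(3-methylbut-2-en-1-yl)-7-(triisopropylsilyloxy)-2,3-dihydro-4H-chromen-4-one F7. TBAF/AcOH in THF at 0 °C then removes both silyl groups and gives 19.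

Step 8. The aryl–rhodium species may be lost to protodeboronation before it inserts into the electron-rich chromone, or may insert into a vinyl group and eliminate the neighbouring aryloxide. Facial discrimination may also be insufficient; should only the sense of induction be opposite, the mirror-image ligand would be used. The fallback gives up catalytic asymmetric induction for a racemic addition and a resolution; it sets out from 10 and 5 and returns at 14. Bromide 10 and Mg turnings in THF give {3-(3-methylbut-2-en-1-yl)-4-[(2-methylbut-3-en-2-yl)oxy]phenyl}magnesium bromide F8. With CuBr·SMe2 (10 mol%) and Me3SiCl in THF at −78 °C, F8 adds 1,4 to chromone 5 and gives the racemic silyl enol ether 5-[(2-methylbut-3-en-2-yl)oxy]-2-{3-(3-methylbut-2-en-1-yl)-4-[(2-methylbut-3-en-2-yl)oxy]phenyl}-7-(triisopropylsilyloxy)-4-(trimethylsilyloxy)-2H-chromene F9. Aqueous NH4Cl work-up hydrolyses it to the racemic flavanone rac-5-[(2-methylbut-3-en-2-yl)oxy]-2-{3-(3-methylbut-2-en-1-yl)-4-[(2-methylbut-3-en-2-yl)oxy]phenyl}-7-(triisopropylsilyloxy)-2,3-dihydro-4H-chromen-4-one F10. Preparative chromatography on a chiral stationary phase (amylose tris(3,5-dimethylphenylcarbamate)) then separates the enantiomers and delivers 14.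

Step 2. O-alkylation of the hydrogen-bonded, peri-hindered 5-oxygen may be slow, and DBU may meanwhile cleave the silyl ether or add to the chromone. The fallback installs the tertiary allyl ether directly under base-free conditions; it sets out from 2 and returns at 5, so compound 4 and step 3 are bypassed. 2-Methylbut-3-en-2-ol is treated with n-BuLi and Boc2O in THF to give tert-butyl 2-methylbut-3-en-2-yl carbonate F11. With Pd(PPh3)4 (2 mol%) in THF at 0 °C, zerovalent palladium ionises F11 to a 1,1-dimethyl-π-allyl complex and tert-butoxide. The tert-butoxide deprotonates the 5-OH of 2, and the phenoxide attacks the more substituted allyl terminus (Tsuji–Trost O-allylation) to give 5.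

Further compounds
F1 | step 9 | 4-bromo-2,6-bis(3-methylbut-2-en-1-yl)phenol | CC(C)=CCc1cc(Br)cc(CC=C(C)C)c1O
F2 | step 9 | tert-butyl[4-bromo-2,6-bis(3-methylbut-2-en-1-yl)phenoxy]dimethylsilane | CC(C)=CCc1cc(Br)cc(CC=C(C)C)c1O[Si](C)(C)C(C)(C)C
F3 | step 9 | [4-(tert-butyldimethylsilyloxy)-3,5-bis(3-methylbut-2-en-1-yl)phenyl]lithium | [Li]c1cc(CC=C(C)C)c(O[Si](C)(C)C(C)(C)C)c(CC=C(C)C)c1
F4 | step 9 | lithium [4-(tert-butyldimethylsilyloxy)-3,5-bis(3-methylbut-2-en-1-yl)phenyl]tri(propan-2-yloxy)borate | CC(C)=CCc1cc([B-](OC(C)C)(OC(C)C)OC(C)C)cc(CC=C(C)C)c1O[Si](C)(C)C(C)(C)C.[Li+]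
F5 | step 9 | [4-(tert-butyldimethylsilyloxy)-3,5-bis(3-methylbut-2-en-1-yl)phenyl]boronic acid | CC(C)=CCc1cc(B(O)O)cc(CC=C(C)C)c1O[Si](C)(C)C(C)(C)C
F6 | step 9 | (2R)-2-[4-(tert-butyldimethylsilyloxy)-3,5-bis(3-methylbut-2-en-1-yl)phenyl]-5-[(2-methylbut-3-en-2-yl)oxy]-7-(triisopropylsilyloxy)-2,3-dihydro-4H-chromen-4-one | CC(C)=CCc1cc([C@H]2CC(=O)c3c(cc(O[Si](C(C)C)(C(C)C)C(C)C)cc3OC(C)(C)C=C)O2)cc(CC=C(C)C)c1O[Si](C)(C)C(C)(C)C
F7 | step 9 | (2R)-2-[4-(tert-butyldimethylsilyloxy)-3,5-bis(3-methylbut-2-en-1-yl)phenyl]-5-hydroxy-6-(3-methylbut-2-en-1-yl)-7-(triisopropylsilyloxy)-2,3-dihydro-4H-chromen-4-one | CC(C)=CCc1cc([C@H]2CC(=O)c3c(cc(O[Si](C(C)C)(C(C)C)C(C)C)c(CC=C(C)C)c3O)O2)cc(CC=C(C)C)c1O[Si](C)(C)C(C)(C)C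
F8 | step 8 | {3-(3-methylbut-2-en-1-yl)-4-[(2-methylbut-3-en-2-yl)oxy]phenyl}magnesium bromide | CC(C)=CCc1cc([Mg]Br)ccc1OC(C)(C)C=C
F9 | step 8 | racemic 5-[(2-methylbut-3-en-2-yl)oxy]-2-{3-(3-methylbut-2-en-1-yl)-4-[(2-methylbut-3-en-2-yl)oxy]phenyl}-7-(triisopropylsilyloxy)-4-(trimethylsilyloxy)-2H-chromene | CC(C)=CCc1cc(C2C=C(O[Si](C)(C)C)c3c(cc(O[Si](C(C)C)(C(C)C)C(C)C)cc3OC(C)(C)C=C)O2)ccc1OC(C)(C)C=C
F10 | step 8 | racemic 5-[(2-methylbut-3-en-2-yl)oxy]-2-{3-(3-methylbut-2-en-1-yl)-4-[(2-methylbut-3-en-2-yl)oxy]phenyl}-7-(triisopropylsilyloxy)-2,3-dihydro-4H-chromen-4-one | CC(C)=CCc1cc(C2CC(=O)c3c(cc(O[Si](C(C)C)(C(C)C)C(C)C)cc3OC(C)(C)C=C)O2)ccc1OC(C)(C)C=C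
F11 | step 2 | tert-butyl 2-methylbut-3-en-2-yl carbonate | CC(C)(C)OC(=O)OC(C)(C)C=C
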